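Target forms one for one from starting material and coupling partner, so in the ash flask measure it as a fraction of the starting material charged. There the coupling partner is the limiting reagent, 0.200 M against 1.20 M. Divide the limiting charge by the starting material charge: this gives 16.7%, the ceiling, the largest share of starting material that can become target. That is the bound from above.

| flask | starting material | coupling partner | time |
|---|---|---|---|
| maple | 0.400 M | 0.400 M |  |
| larch | 0.160 M | 0.160 M |  |
| elm | 0.600 M | 0.400 M |  |
| cedar | 0.400 M | 0.600 M |  |
| ash | 1.20 M | 0.200 M | 8.0 h |

- maple run (time / h: [target] / M): 0.32: 0.017; 0.72: 0.025; 1.6: 0.064; 3.6: 0.156; 8.0: 0.249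
- larch run (time / h: [target] / M): 0.32: 0.004; 0.72: 0.012; 1.6: 0.026; 3.6: 0.034; 8.0: 0.060
- elm run (time / h: [target] / M): 0.32: 0.015; 0.72: 0.043; 1.6: 0.085; 3.6: 0.207; 8.0: 0.287
- cedar run (time / h: [target] / M): 0.32: 0.019; 0.72: 0.028; 1.6: 0.092; 3.6: 0.208; 8.0: 0.290

(scatter of a reading: 0.004 M)

1. the power of [starting material] that the first rate follows, about the charge of the maple run; measure it at two percent of starting material made into target (one fixed amount of target, the same in the runs compared)
2. the power of [coupling partner] that the first rate follows, about the charge of the maple run; measure it at two percent of starting material made into target
3. target in the ash run at 8.0 h, as a share of the starting material charged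

- Overall: starting material + coupling partner -> target.
- Constant volume, constant temperature.
- "The second partner" is coupling partner.
- An order is taken over about fifteen percent of the charge, up and down.

For a bound from below, take the two runs with equal charges, larch and maple, and divide the last reading of each by its limiting charge. Larch reached 0.375 of its limiting charge by 8.0 h, which would put ash at 6.26%. Now tighten it with maple, which reached 0.622. At 1.6 h, elm reads 0.085 M and cedar 0.092 M against 0.064 M for maple, so the extra charge of either partner raises early target by a similar amount. Use the product of the two charges as a rough guide to speed. In ash it is 1.50 times that of maple, and ash has half the coupling partner to use up. So expect ash to fill at least the maple fraction, which gives 10.4%. My bracket runs from there to the ceiling.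

The forecast gives orders of 0.7 and 0.7 and a yield of 15.2%, within 12% to 16.6%. Its yield stands inside my bracket, and it says “The cap is 16.7%.”

The ash flask gives 11.7%. The orders come out at 0.65 for starting material and 0.65 for coupling partner.

    starting material + coupling partner ⇌ intermediate, settled at all times (8.160 M⁻¹)
    starting material + coupling partner → target (1.307 M⁻¹ h⁻¹)
    starting material + coupling partner + target → 2 target (13.86 M⁻² h⁻¹)
    target → decomposed product (0.05184 h⁻¹)

Divide the result by the ceiling: ash filled 0.701 of it. Now take elm, whose ceiling is 66.7%. Its reading of 0.287 M at 8.0 h is 47.8% of its starting material, which fills 0.717 of that ceiling.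

The numbers in the tables were computed from invented constants; the scatter is artificial.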